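Everything rests on cutting the C3–C4 bond of ring A. The feature exploited is the C4 methyl carbinol, which is attached to C5 and stands 1,3 to the C6 oxygen of ring B: an acetyl group on C5 can accept a C3 nucleophile tethered through C1–C2 to C10. In one operation a samarium Barbier cyclisation of a primary iodide forms C3–C4, closes ring A as a trans-decalin and sets the C4 stereocentre through a chelate between the ketone oxygen and O6. The precursor is a fully substituted ring B carrying 5β-acetyl, 6β-benzyloxymethoxy, 7β-isopropyl, 10β-methyl and a 10α 3-iodopropyl arm, assembled from (R)-piperitone.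

Key step: step 9

Remarks on the chemistry (conventions, corrections, assumptions)
- All intermediates carry the eudesmane numbers of the target (ring B = C5–C10, arm = C1–C3, acetyl = C4 and C15); β is the face of the C10 methyl group, α the opposite face.
- The isopropyl-bearing carbon of (R)-piperitone is epimeric to C7 of the target (7α here). It is kept as a relay that steers C10 and C5 in step 1 and is inverted in step 3 under kinetic control, because base equilibration of the two C7 epimers is estimated to be almost thermoneutral.
- O6 is carried as a benzyloxymethyl (BOM) ether and not as a methoxymethyl ether: it chelates equally well, but it leaves by neutral hydrogenolysis, which avoids acid next to the syn-axial tertiary C4 hydroxyl (methylene acetal formation, dehydration).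
- The aldol hydroxyl (O4) is silylated before the C6 ketone is reduced, so that O4 and O6 are never free at the same time.
- The carbinol carbon C4 formed in step 1 is a mixture of epimers (left undefined in the SMILES of 6–13); it is erased in step 8.
- Assumption: (3-bromopropoxy)(tert-butyl)dimethylsilane is taken as a catalogue compound. Fe(dbm)3 is tris(dibenzoylmethanato)iron, Fe(C15H11O2)3.

Step 1
Reactants: 1 (R)-piperitone; 2 (3-bromopropoxy)(tert-butyl)dimethylsilane; 3 acetaldehyde
Product: 6 aldol adduct (C6 ketone with 5β-(1-hydroxyethyl) group), via Grignard reagent 4 (not isolated), via magnesium enolate 5 (not isolated)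
Conditions: 2, Mg, Et2O, 35 °C; then 1, Cu(OTf)2 (3 mol %), chiral C2-symmetric 4,5-diphenylimidazolinium chloride (carbene precursor, 4 mol %, antipode matched to addition cis to the isopropyl group), Et2O, 0 °C; then 3, −78 °C; then H2O
Reagents that add atoms: none
Why: Copper-catalysed asymmetric conjugate addition of Grignard reagent 4 to the β,β-disubstituted enone builds the C10 quaternary centre with the arm entering axially, cis to the pseudoequatorial isopropyl group (ligand and substrate matched), and magnesium enolate 5 is then trapped in an aldol addition in which acetaldehyde approaches C5 axially, anti to the new arm and to the C7 substituent, so that C10 and C5 are set in one flask while C4 forms as an inconsequential mixture.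

Step 2
Reactants: 6 aldol adduct
Product: 7 triethylsilyl ether of the aldol adduct
Conditions: TESOTf, 2,6-lutidine, CH2Cl2, −78 °C
Reagents that add atoms: triethylsilyl trifluoromethanesulfonate, CC[Si](CC)(CC)OS(=O)(=O)C(F)(F)F
Why: Silyl ether formation with a silyl triflate and a hindered pyridine base is fast at the hydroxyl even at −78 °C and closes the retro-aldol and dehydration pathways of the free β-hydroxy ketone before a strong base is used.

Step 3
Reactants: 7 triethylsilyl ether (7α-isopropyl ketone)
Product: 9 7β-isopropyl ketone (C7 epimer of 7), via lithium enolate 8 (not isolated)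
Conditions: LiN(i-Pr)2, THF, −78 to −40 °C; then AcOH, THF, −78 °C
Reagents that add atoms: none
Why: Regioselective kinetic enolisation followed by kinetic protonation: the amide base should remove the accessible C7 hydrogen and not the C5 hydrogen buried between the quaternary C10 and the silyloxyethyl branch, and the C6=C7 enolate 8 should be protonated on its α face in a chair-like approach that meets only hydrogens, the β face being screened by the C5 side chain, which inverts C7 to the 7β-isopropyl configuration.

Step 4
Reactants: 9 7β-isopropyl ketone
Product: 10 axial 6β-alcohol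
Conditions: LiBH(s-Bu)3, THF, −78 °C; then H2O
Reagents that add atoms: none
Why: Bulky-hydride reduction of a 2,6-disubstituted cyclohexanone: LiBH(s-Bu)3 should attack along the equatorial trajectory on the α face because the axial trajectory is blocked by the axial C10 methyl group, giving the axial 6β-alcohol cis to both equatorial neighbours.

Step 5
Reactants: 10 axial 6β-alcohol
Product: 11 6β-benzyloxymethyl ether
Conditions: BOMCl, i-Pr2NEt, CH2Cl2, 40 °C
Reagents that add atoms: benzyl chloromethyl ether, ClCOCc1ccccc1
Why: Alkoxymethylation (Williamson-type O-alkylation) of the hindered axial hydroxyl with a small, very reactive electrophile installs an acetal ether that can chelate samarium and is later cleaved without acid.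

Step 6
Reactants: 11 6β-benzyloxymethyl ether
Product: 12 diol (free C4 carbinol and free primary C3 hydroxyl)
Conditions: Bu4NF, THF, rt
Reagents that add atoms: none
Why: Fluoride-induced desilylation cleaves both the triethylsilyl and the tert-butyldimethylsilyl ether through Si–F bond formation and leaves the acetal ether intact.

Step 7
Reactants: 12 diol
Product: 13 primary iodide with free C4 carbinol
Conditions: iodine, PPh3, imidazole, CH2Cl2, 0 °C
Reagents that add atoms: iodine, II
Why: In the Appel iodination the unhindered primary hydroxyl is activated by the phosphine–iodine reagent and displaced by iodide (SN2) far faster than the secondary carbinol, which is flanked by the quaternary C10 and the ring.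

Step 8
Reactants: 13 primary iodide with free C4 carbinol
Product: 14 iodo ketone (5β-acetyl, 6β-OBOM, 7β-isopropyl, 10β-methyl, 10α-(3-iodopropyl))
Conditions: Dess–Martin periodinane, NaHCO3, CH2Cl2, 0 °C to rt
Reagents that add atoms: none
Why: Dess–Martin oxidation turns the secondary carbinol into the methyl ketone under buffered, non-basic conditions that tolerate the primary iodide and cannot epimerise C5 or expel the β-acetal oxygen by E1cB elimination; both C4 epimers converge on one ketone.

Step 9
Reactants: 14 iodo ketone
Product: 16 5α-eudesmane-4β,6β-diol 6-benzyloxymethyl ether, via alkylsamarium diiodide 15 (not isolated)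
Conditions: SmI2 (2.5 equiv), Fe(dbm)3 (2 mol %), THF, −78 °C to rt; then H2O
Reagents that add atoms: none
Why: Two single-electron transfers from divalent samarium convert the C3–iodine bond into a C3–samarium bond (trivalent samarium, 15), and this organometallic adds to the C4 carbonyl in a Barbier-type 1,2-addition; the closest known reaction type is the samarium diiodide cyclisation of ω-iodoalkyl ketones under iron catalysis, including β-oxygenated cases with chelation-based 1,3-induction. Ring A closes in a 6-exo-trig mode through a chair transition state in which the C5–C4 and C10–C1 bonds are both equatorial on ring B, so the trans ring fusion follows from the existing C5 and C10 centres. The new C4 stereocentre is controlled by a six-membered chelate in which samarium binds the carbonyl oxygen and the axial 6β acetal oxygen; this holds O4 on the β face (axial in ring A) and leaves the C15 methyl equatorial (α), an arrangement that also avoids a syn-axial clash of C15 with C14 and O6. The step needs chemoselectivity (reduction of the iodide before the ketone, no reductive loss of the β-alkoxy group, no epimerisation at C5) and facial selectivity at C4; the first should be secured by the fast reduction of a primary iodide in HMPA-free THF at low temperature and by the non-basic medium, the second by the chelate and the rigid chair of ring B.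

Step 10
Reactants: 16 5α-eudesmane-4β,6β-diol 6-benzyloxymethyl ether
Product: 18 5α-eudesmane-4β,6β-diol, via hemiformal 17 (not isolated)
Conditions: H2 (1 atm), Pd/C, EtOAc, rt
Reagents that add atoms: none
Why: Catalytic hydrogenolysis of the benzylic C–O bond gives hemiformal 17, which loses formaldehyde spontaneously, so O6 is freed under neutral conditions that can neither dehydrate the tertiary C4 carbinol nor tie it to O6 as a methylene acetal.

Step 11
Reactants: 19 isoferulic acid
Product: 20 O-acetylisoferulic acid
Conditions: Ac2O, pyridine, rt; then H2O
Reagents that add atoms: acetic anhydride, CC(=O)OC(C)=O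
Why: O-Acetylation of the phenol by the anhydride under pyridine catalysis masks the only competing nucleophile of the acid, and the aqueous work-up returns the free carboxylic acid.

Step 12
Reactants: 18 5α-eudesmane-4β,6β-diol; 20 O-acetylisoferulic acid
Product: 22 6-O-(O-acetylisoferuloyl) ester of the diol, via acid chloride 21 (not isolated)
Conditions: 20, (COCl)2, DMF (cat.), CH2Cl2, 0 °C to rt, evaporate; then 18, DMAP (cat.), Et3N, CH2Cl2, 0 to 40 °C
Reagents that add atoms: none
Why: Acylation by the acid chloride under nucleophilic catalysis by DMAP should esterify the secondary axial C6 hydroxyl, while the tertiary C4 hydroxyl is too hindered to react and the E alkene and the aryl acetate are spectators.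

Step 13
Reactants: 22 6-O-(O-acetylisoferuloyl) ester
Product: 23 target, 5α-eudesmane-4β,6β-diol 6-O-(E)-isoferulate
Conditions: K2CO3 (cat.), MeOH, 0 °C
Reagents that add atoms: none
Why: Base-catalysed transesterification with methanol should remove the activated aryl acetate far faster than it attacks the hindered, conjugated C6 ester, releasing the free phenol of the target.

Compound list
1 | (R)-piperitone, (6R)-3-methyl-6-(propan-2-yl)cyclohex-2-en-1-one | O=C1C=C(C)CC[C@@H]1C(C)C | starting material
2 | (3-bromopropoxy)(tert-butyl)dimethylsilane | BrCCCO[Si](C)(C)C(C)(C)C | starting material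
3 | acetaldehyde | CC=O | starting material
4 | [3-(tert-butyldimethylsilyloxy)propyl]magnesium bromide, formed in the flask | Br[Mg]CCCO[Si](C)(C)C(C)(C)C | intermediate
5 | bromomagnesium C5=C6 enolate with 10β-methyl, 10α-(3-silyloxypropyl), 7α-isopropyl, formed in the flask | Br[Mg]OC1=C[C@](C)(CCCO[Si](C)(C)C(C)(C)C)CC[C@@H]1C(C)C | intermediate
6 | aldol adduct: C6 ketone, 5β-(1-hydroxyethyl) (5α-H), 7α-isopropyl, 10β-methyl, 10α-[3-(tert-butyldimethylsilyloxy)propyl]; C4 epimers | O=C1[C@@H](C(C)O)[C@](C)(CCCO[Si](C)(C)C(C)(C)C)CC[C@@H]1C(C)C | intermediate
7 | O4-triethylsilyl ether of 6 (7α-isopropyl) | O=C1[C@@H](C(C)O[Si](CC)(CC)CC)[C@](C)(CCCO[Si](C)(C)C(C)(C)C)CC[C@@H]1C(C)C | intermediate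
8 | lithium C6=C7 enolate of 7, formed in the flask | CC(C)C1=C(O[Li])[C@@H](C(C)O[Si](CC)(CC)CC)[C@](C)(CCCO[Si](C)(C)C(C)(C)C)CC1 | intermediate
9 | C7 epimer of 7: C6 ketone, 5β side chain, 7β-isopropyl, 10β-methyl, 10α arm | O=C1[C@@H](C(C)O[Si](CC)(CC)CC)[C@](C)(CCCO[Si](C)(C)C(C)(C)C)CC[C@H]1C(C)C | intermediate
10 | axial 6β-alcohol, all-cis at C5, C6 and C7 | O[C@H]1[C@@H](C(C)O[Si](CC)(CC)CC)[C@](C)(CCCO[Si](C)(C)C(C)(C)C)CC[C@H]1C(C)C | intermediate
11 | 6β-benzyloxymethyl ether of 10 | c1ccccc1COCO[C@H]1[C@@H](C(C)O[Si](CC)(CC)CC)[C@](C)(CCCO[Si](C)(C)C(C)(C)C)CC[C@H]1C(C)C | intermediate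
12 | diol: 6β-OBOM, 5β-(1-hydroxyethyl), 10α-(3-hydroxypropyl) | c1ccccc1COCO[C@H]1[C@@H](C(C)O)[C@](C)(CCCO)CC[C@H]1C(C)C | intermediate
13 | iodo alcohol: 6β-OBOM, 5β-(1-hydroxyethyl), 10α-(3-iodopropyl) | c1ccccc1COCO[C@H]1[C@@H](C(C)O)[C@](C)(CCCI)CC[C@H]1C(C)C | intermediate
14 | key-step precursor: 5β-acetyl-6β-(benzyloxymethoxy)-7β-isopropyl-10β-methyl-10α-(3-iodopropyl)cyclohexane | c1ccccc1COCO[C@H]1[C@@H](C(C)=O)[C@](C)(CCCI)CC[C@H]1C(C)C | intermediate
15 | alkylsamarium diiodide derived from 14, formed in the flask | c1ccccc1COCO[C@H]1[C@@H](C(C)=O)[C@](C)(CCC[Sm](I)I)CC[C@H]1C(C)C | intermediate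
16 | key-step product: 5α-eudesmane-4β,6β-diol 6-benzyloxymethyl ether (4α-methyl, 4β-hydroxyl, trans-decalin) | c1ccccc1COCO[C@H]1[C@@H]2[C@](C)(CCC[C@]2(C)O)CC[C@H]1C(C)C | intermediate
17 | O6-hydroxymethyl ether (hemiformal) of the diol, formed in the flask | OCO[C@H]1[C@@H]2[C@](C)(CCC[C@]2(C)O)CC[C@H]1C(C)C | intermediate
18 | 5α-eudesmane-4β,6β-diol (7β-isopropyl, 10β-methyl) | O[C@H]1[C@@H]2[C@](C)(CCC[C@]2(C)O)CC[C@H]1C(C)C | intermediate
19 | isoferulic acid, (E)-3-(3-hydroxy-4-methoxyphenyl)prop-2-enoic acid | COc1ccc(/C=C/C(=O)O)cc1O | starting material
20 | O-acetylisoferulic acid, (E)-3-(3-acetoxy-4-methoxyphenyl)prop-2-enoic acid | COc1ccc(/C=C/C(=O)O)cc1OC(C)=O | intermediate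
21 | O-acetylisoferuloyl chloride, formed in the flask | COc1ccc(/C=C/C(Cl)=O)cc1OC(C)=O | intermediate
22 | 6-O-[(E)-3-(3-acetoxy-4-methoxyphenyl)prop-2-enoyl] ester of 18 | COc1ccc(/C=C/C(=O)O[C@H]2[C@@H]3[C@](C)(CCC[C@]3(C)O)CC[C@H]2C(C)C)cc1OC(C)=O | intermediate
23 | 5α-eudesmane-4β,6β-diol 6-O-(E)-isoferulate (CNP0291757.1) | COc1ccc(/C=C/C(=O)O[C@H]2[C@@H]3[C@](C)(CCC[C@]3(C)O)CC[C@H]2C(C)C)cc1O | target

Total step count: 13
Longest linear sequence: 12 steps (steps 1–10, 12 and 13 from (R)-piperitone); step 11 is a one-step side branch.

Steps most likely to fail

Risk 1, step 9 (key step). The carbon–iodine bond may be reduced without ring closure (protonation of the organosamarium), electron transfer to the ketone may lead to loss of the β-alkoxy group, or the carbonyl may be attacked on the wrong face. The fallback abandons single-electron chemistry for a polar anionic cyclisation. It sets out from 14: iodine–lithium exchange with t-BuLi (2.1 equiv, Et2O–pentane, −100 °C), which for a primary iodide at this temperature is known to outrun addition of the reagent to a ketone, would give the alkyllithium F1. F1 adds to the lithium-chelated acetyl group in the same 6-exo sense, and after aqueous quench the route is rejoined at 16.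

Risk 2, step 3. Enolisation may occur on the C5 side with loss of the silyloxy group, or protonation may take place on both faces and leave C7 as a mixture. The fallback replaces the protonation by a hydrogenation. It sets out from 7: dehydrogenation with IBX (DMSO, 70 °C) toward C8, the only ring carbon β to the carbonyl that bears hydrogen, would give the C7=C8 enone F2. Hydrogenation of F2 (H2, Pd/C, EtOAc) from the α face, opposite the C10 methyl group and the C5 side chain, should deliver the 7α hydrogen and come back to the route at 9.

Risk 3, step 1. Conjugate addition to the hindered, α′-substituted enone may stall, facial selectivity at C10 may be low, or the aldol addition at the congested magnesium enolate may revert. The fallback separates the two events and changes both mechanisms. It sets out from 1 and Grignard reagent 4 (made from 2): a chlorotrimethylsilane-accelerated conjugate addition under achiral copper catalysis (CuBr·SMe2 10 mol %, Me3SiCl, THF, −78 °C; substrate control, arm cis to the isopropyl group by axial attack) would give the isolable trimethylsilyl enol ether F3. A Mukaiyama aldol reaction of F3 with 3 (BF3·OEt2, CH2Cl2, −78 °C), which is irreversible and should show the same anti approach at C5, rejoins the route at 6.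

Further compounds
F1 | step 9 | alkyllithium derived from 14 (3-lithiopropyl arm) | c1ccccc1COCO[C@H]1[C@@H](C(C)=O)[C@](C)(CCC[Li])CC[C@H]1C(C)C
F2 | step 3 | C7=C8 enone derived from 7 | O=C1[C@@H](C(C)O[Si](CC)(CC)CC)[C@](C)(CCCO[Si](C)(C)C(C)(C)C)CC=C1C(C)C
F3 | step 1 | trimethylsilyl C5=C6 enol ether (10β-methyl, 10α-silyloxypropyl, 7α-isopropyl) | C[Si](C)(C)OC1=C[C@](C)(CCCO[Si](C)(C)C(C)(C)C)CC[C@@H]1C(C)C
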